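**Plan**

- Ring numbering: C-1 bears the ester oxygen, C-2 is the ring CH2, C-3=C-4 is the alkene (methyl on C-4), C-5 bears CH2OAr, C-6 the two methyl groups. Retrosynthesis: cut the ester C–O bond, take the C-1 carbinol back to a ketone, cut the aryl ether C–O bond, mask the ketone as a dioxolane, then open the ring at C-1–C-2 and C-3=C-4 together, releasing C-2/C-3 as a vinylphosphonium salt.
- Enabling feature: in the cyclohexene ring the oxygenated C-1 is homoallylic to the trisubstituted C-3=C-4 alkene and C-4 carries a methyl group. A two-carbon bridge therefore joins a carbon that can be a masked acyl radical (acetal C–H) to a carbon that can be a methyl ketone.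
- Forward: the open chain C-1/C-6/C-5/C-4 (acetal, gem-dimethyl, CH–CH2O, acetyl) is built with an oxazolidinone auxiliary. The cyclohexene, the only ring made, is closed in one operation by radical C–H addition to vinyltriphenylphosphonium bromide and intramolecular Wittig olefination. The dioxolane is then removed, and the coumarin ether and the ester are attached last.
- Stereochemistry: C-5 comes from the titanium-enolate hydroxymethylation controlled by (R)-4-benzyloxazolidinone; C-1 from axial hydride delivery to the ring ketone, cis to the C-5 side chain; the ester α-centre is bought as (R)-2-methylbutanoic acid.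

Key step: step 8

Remark: the target is read as the (1R,5S) ring (acyloxy and aryloxymethyl groups cis) esterified with (R)-2-methylbutanoic acid, and this acid is assumed to be purchasable in enantiopure form.

**Route**

Step 1
Reactants: 1 3,3-dimethylpent-4-enoic acid; 2 (4R)-4-benzyl-1,3-oxazolidin-2-one
Product: 4 (4R)-4-benzyl-3-(3,3-dimethylpent-4-enoyl)-1,3-oxazolidin-2-one, via mixed pivalic anhydride 3 (not isolated)
Conditions: PivCl, Et3N, THF, −20 °C; then LiCl, 2, −20 °C → rt
Reagents that add atoms: none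
Why: N-acylation of the lithium-chloride-activated oxazolidinone by the mixed pivalic anhydride is the standard one-pot entry to N-acyl Evans auxiliaries and should occur at the unhindered acyl carbonyl of 3.

Step 2
Reactants: 4 (4R)-4-benzyl-3-(3,3-dimethylpent-4-enoyl)-1,3-oxazolidin-2-one
Product: 6 (4R)-4-benzyl-3-[(2S)-2-(hydroxymethyl)-3,3-dimethylpent-4-enoyl]-1,3-oxazolidin-2-one, via titanium enolate 5 (not isolated)
Conditions: TiCl4, i-Pr2NEt, CH2Cl2, 0 °C; then 1,3,5-trioxane, TiCl4, 0 °C
Reagents that add atoms: 1,3,5-trioxane, C1OCOCO1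
Why: Evans hydroxymethylation (titanium-enolate aldol with formaldehyde released from trioxane), in which the chelated (Z)-enolate should be attacked on the face opposite the benzyl group, setting the (2S) centre that becomes C-5 of the ring.

Step 3
Reactants: 6 (4R)-4-benzyl-3-[(2S)-2-(hydroxymethyl)-3,3-dimethylpent-4-enoyl]-1,3-oxazolidin-2-one
Product: 7 (4R)-4-benzyl-3-[(2S)-2-{[(tert-butyldimethylsilyl)oxy]methyl}-3,3-dimethylpent-4-enoyl]-1,3-oxazolidin-2-one
Conditions: TBSCl, imidazole, DMF, rt
Reagents that add atoms: tert-butyldimethylsilyl chloride, CC(C)(C)[Si](C)(C)Cl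
Why: Standard silylation of a primary alcohol, giving an ether that should carry the hydroxymethyl group through the organolithium and base steps.

Step 4
Reactants: 7 (4R)-4-benzyl-3-[(2S)-2-{[(tert-butyldimethylsilyl)oxy]methyl}-3,3-dimethylpent-4-enoyl]-1,3-oxazolidin-2-one
Product: 9 (4R)-4-benzyl-3-[(2S)-2-{[(tert-butyldimethylsilyl)oxy]methyl}-3,3-dimethyl-4-oxobutanoyl]-1,3-oxazolidin-2-one, via ozonide 8 (not isolated)
Conditions: O3, CH2Cl2, −78 °C; then Me2S, −78 °C → rt
Reagents that add atoms: ozone, [O-][O+]=O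
Why: Ozonolysis of the monosubstituted alkene with reductive work-up should unmask the future C-1 as an aldehyde that has no α-hydrogen and therefore cannot enolise.

Step 5
Reactants: 9 (4R)-4-benzyl-3-[(2S)-2-{[(tert-butyldimethylsilyl)oxy]methyl}-3,3-dimethyl-4-oxobutanoyl]-1,3-oxazolidin-2-one
Product: 10 (4R)-4-benzyl-3-[(2S)-2-{[(tert-butyldimethylsilyl)oxy]methyl}-3-(1,3-dioxolan-2-yl)-3-methylbutanoyl]-1,3-oxazolidin-2-one
Conditions: (TMSOCH2)2, TMSOTf (cat.), CH2Cl2, −78 → −20 °C
Reagents that add atoms: 1,2-bis(trimethylsilyloxy)ethane, C[Si](C)(C)OCCO[Si](C)(C)C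
Why: Aprotic acetalisation under silyl triflate catalysis (Noyori conditions) should convert only the aldehyde, spare the silyl ether and the imide, and install the doubly oxygen-activated C–H bond needed in step 8.

Step 6
Reactants: 10 (4R)-4-benzyl-3-[(2S)-2-{[(tert-butyldimethylsilyl)oxy]methyl}-3-(1,3-dioxolan-2-yl)-3-methylbutanoyl]-1,3-oxazolidin-2-one
Product: 12 (2S)-2-{[(tert-butyldimethylsilyl)oxy]methyl}-3-(1,3-dioxolan-2-yl)-3-methylbutanoic acid, via peroxy acid 11 (not isolated)
Conditions: LiOH, H2O2, THF–H2O (3:1), 0 °C; then aq. Na2SO3; then 1 M HCl to pH 4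
Reagents that add atoms: hydrogen peroxide, OO
Why: Lithium hydroperoxide cleaves N-acyloxazolidinones at the exocyclic carbonyl without epimerising the α-centre, and sulfite should reduce the peroxy acid to the acid.

Step 7
Reactants: 12 (2S)-2-{[(tert-butyldimethylsilyl)oxy]methyl}-3-(1,3-dioxolan-2-yl)-3-methylbutanoic acid
Product: 14 (3S)-3-{[(tert-butyldimethylsilyl)oxy]methyl}-4-(1,3-dioxolan-2-yl)-4-methylpentan-2-one, via dilithium gem-diolate 13 (not isolated)
Conditions: MeLi (3 equiv), Et2O, −78 → 0 °C; then inverse quench into cold aq. NH4Cl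
Reagents that add atoms: methyllithium, [Li]C
Why: Addition of methyllithium to the lithium carboxylate stops at the stable gem-diolate, which releases the methyl ketone only on quench, so neither over-addition nor epimerisation of the α-centre is expected.

Step 8
Reactants: 14 (3S)-3-{[(tert-butyldimethylsilyl)oxy]methyl}-4-(1,3-dioxolan-2-yl)-4-methylpentan-2-one; 15 vinyltriphenylphosphonium bromide
Product: 18 tert-butyl(dimethyl){[(9S)-8,10,10-trimethyl-1,4-dioxaspiro[4.5]dec-7-en-9-yl]methoxy}silane, via phosphonium bromide 16 (not isolated), via phosphorus ylide 17 (not isolated)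
Conditions: 15 (1.5 equiv), (n-Bu4N)4[W10O32] (2 mol %), MeCN, 390 nm LEDs, 25 °C; then solvent exchange to THF, KHMDS, −78 °C → 45 °C
Reagents that add atoms: none
Why: Proposed new method: photoexcited decatungstate should abstract the acetal hydrogen of 14 (the weakest and most hydridic C–H bond, flanked by two oxygens), the nucleophilic dioxolan-2-yl radical should add to the CH2 terminus of the vinylphosphonium ion (C-1–C-2 bond), the α-phosphonio radical should take back an electron and a proton from the reduced polyoxometalate to give salt 16, and KHMDS should then form ylide 17, whose carbon attacks the methyl ketone intramolecularly (Wittig olefination, C-3=C-4 bond). The closest known reaction types are the decatungstate- or aryl-ketone-sensitised C–H addition of 1,3-dioxolanes to electron-poor alkenes (Giese reaction), radical addition to vinylphosphonium salts followed by Wittig olefination, and the Schweizer Michael–Wittig annulation with vinyltriphenylphosphonium bromide. The cyclohexene is closed at C-3=C-4 by 6-exo attack of the ylide carbon on the ketone and collapse of the oxaphosphetane, favoured by the gem-dimethyl and ketal carbons in the chain (Thorpe–Ingold effect), so the alkene can only be endocyclic, trisubstituted and placed at the former carbonyl carbon. No stereocentre is formed, because the radical carbon becomes a non-stereogenic ketal carbon, and the (S) centre next to the ketone should survive because enolisation towards this hindered tertiary carbon is slow beside ylide formation at low temperature. The step needs site selectivity in the hydrogen abstraction (acetal C–H against the ether CH2–O and α-keto C–H bonds, secured by bond strength and polarity matching with the electrophilic oxo radical) and chemoselectivity afterwards, which the dioxolane secures: as an acyl-radical equivalent it cannot lose CO, and it leaves no C-1 carbonyl that would allow E1cB loss of PPh3 from 16 or later conjugation of the alkene.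

Step 9
Reactants: 18 tert-butyl(dimethyl){[(9S)-8,10,10-trimethyl-1,4-dioxaspiro[4.5]dec-7-en-9-yl]methoxy}silane
Product: 19 (3S)-3-(hydroxymethyl)-2,2,4-trimethylcyclohex-4-en-1-one
Conditions: AcOH–THF–H2O (3:1:1), 40 °C
Reagents that add atoms: water, O
Why: Aqueous acetic acid should hydrolyse the dioxolane and the primary silyl ether together while being too weak an acid to move the β,γ-double bond into conjugation with the new ketone.

Step 10
Reactants: 19 (3S)-3-(hydroxymethyl)-2,2,4-trimethylcyclohex-4-en-1-one; 20 umbelliferone (7-hydroxy-2H-chromen-2-one)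
Product: 21 7-{[(1S)-2,6,6-trimethyl-5-oxocyclohex-2-en-1-yl]methoxy}-2H-chromen-2-one
Conditions: PPh3, DIAD, THF, 0 °C → rt
Reagents that add atoms: none
Why: Mitsunobu etherification, in which the acidic phenol (pKa about 8) displaces the activated primary hydroxyl by SN2 at CH2, so no stereocentre is involved and no strong base touches the β,γ-unsaturated ketone.

Step 11
Reactants: 21 7-{[(1S)-2,6,6-trimethyl-5-oxocyclohex-2-en-1-yl]methoxy}-2H-chromen-2-one
Product: 22 7-{[(1S,5R)-5-hydroxy-2,6,6-trimethylcyclohex-2-en-1-yl]methoxy}-2H-chromen-2-one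
Conditions: NaBH4, CeCl3·7H2O, MeOH, −78 → −40 °C
Reagents that add atoms: none
Why: Luche reduction is 1,2-selective for the ketone over the coumarin, and the small hydride is expected to attack along the axial trajectory on the face opposite the neighbouring aryloxymethyl group (the other face is screened by an axial methyl of the gem-dimethyl carbon), giving the equatorial (R) alcohol cis to that group.

Step 12
Reactants: 22 7-{[(1S,5R)-5-hydroxy-2,6,6-trimethylcyclohex-2-en-1-yl]methoxy}-2H-chromen-2-one; 23 (2R)-2-methylbutanoic acid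
Product: 24 (1R,5S)-4,6,6-trimethyl-5-{[(2-oxo-2H-chromen-7-yl)oxy]methyl}cyclohex-3-en-1-yl (2R)-2-methylbutanoate
Conditions: DCC, DMAP (cat.), CH2Cl2, 0 °C → rt
Reagents that add atoms: none
Why: Steglich esterification should acylate the hindered secondary alcohol through the acylpyridinium ion with retention at the carbinol carbon and at the α-centre of the acid.

**Compound list**

1 | 3,3-dimethylpent-4-enoic acid | C=CC(C)(C)CC(=O)O | starting material
2 | (4R)-4-benzyl-1,3-oxazolidin-2-one | O=C1N[C@H](Cc2ccccc2)CO1 | starting material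
3 | 2,2-dimethylpropanoic 3,3-dimethylpent-4-enoic anhydride (mixed pivalic anhydride) | C=CC(C)(C)CC(=O)OC(=O)C(C)(C)C | intermediate
4 | (4R)-4-benzyl-3-(3,3-dimethylpent-4-enoyl)-1,3-oxazolidin-2-one | O=C1OC[C@@H](Cc2ccccc2)N1C(=O)CC(C)(C)C=C | intermediate
5 | trichlorotitanium (Z)-enolate of 4 | O=C1OC[C@@H](Cc2ccccc2)N1/C(O[Ti](Cl)(Cl)Cl)=C/C(C)(C)C=C | intermediate
6 | (4R)-4-benzyl-3-[(2S)-2-(hydroxymethyl)-3,3-dimethylpent-4-enoyl]-1,3-oxazolidin-2-one | O=C1OC[C@@H](Cc2ccccc2)N1C(=O)[C@H](CO)C(C)(C)C=C | intermediate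
7 | (4R)-4-benzyl-3-[(2S)-2-{[(tert-butyldimethylsilyl)oxy]methyl}-3,3-dimethylpent-4-enoyl]-1,3-oxazolidin-2-one | O=C1OC[C@@H](Cc2ccccc2)N1C(=O)[C@H](CO[Si](C)(C)C(C)(C)C)C(C)(C)C=C | intermediate
8 | (4R)-4-benzyl-3-[(2S)-2-{[(tert-butyldimethylsilyl)oxy]methyl}-3-methyl-3-(1,2,4-trioxolan-3-yl)butanoyl]-1,3-oxazolidin-2-one (ozonide) | O=C1OC[C@@H](Cc2ccccc2)N1C(=O)[C@H](CO[Si](C)(C)C(C)(C)C)C(C)(C)C3OCOO3 | intermediate
9 | (4R)-4-benzyl-3-[(2S)-2-{[(tert-butyldimethylsilyl)oxy]methyl}-3,3-dimethyl-4-oxobutanoyl]-1,3-oxazolidin-2-one | O=C1OC[C@@H](Cc2ccccc2)N1C(=O)[C@H](CO[Si](C)(C)C(C)(C)C)C(C)(C)C=O | intermediate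
10 | (4R)-4-benzyl-3-[(2S)-2-{[(tert-butyldimethylsilyl)oxy]methyl}-3-(1,3-dioxolan-2-yl)-3-methylbutanoyl]-1,3-oxazolidin-2-one | O=C1OC[C@@H](Cc2ccccc2)N1C(=O)[C@H](CO[Si](C)(C)C(C)(C)C)C(C)(C)C3OCCO3 | intermediate
11 | (2S)-2-{[(tert-butyldimethylsilyl)oxy]methyl}-3-(1,3-dioxolan-2-yl)-3-methylbutaneperoxoic acid | OOC(=O)[C@H](CO[Si](C)(C)C(C)(C)C)C(C)(C)C1OCCO1 | intermediate
12 | (2S)-2-{[(tert-butyldimethylsilyl)oxy]methyl}-3-(1,3-dioxolan-2-yl)-3-methylbutanoic acid | OC(=O)[C@H](CO[Si](C)(C)C(C)(C)C)C(C)(C)C1OCCO1 | intermediate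
13 | dilithium (3S)-3-{[(tert-butyldimethylsilyl)oxy]methyl}-4-(1,3-dioxolan-2-yl)-4-methylpentane-2,2-diolate | [Li]OC(C)(O[Li])[C@H](CO[Si](C)(C)C(C)(C)C)C(C)(C)C1OCCO1 | intermediate
14 | (3S)-3-{[(tert-butyldimethylsilyl)oxy]methyl}-4-(1,3-dioxolan-2-yl)-4-methylpentan-2-one | CC(=O)[C@H](CO[Si](C)(C)C(C)(C)C)C(C)(C)C1OCCO1 | intermediate
15 | vinyltriphenylphosphonium bromide | C=C[P+](c1ccccc1)(c1ccccc1)c1ccccc1.[Br-] | starting material
16 | [2-(2-{(3S)-3-{[(tert-butyldimethylsilyl)oxy]methyl}-2-methyl-4-oxopentan-2-yl}-1,3-dioxolan-2-yl)ethyl]triphenylphosphonium bromide | CC(=O)[C@H](CO[Si](C)(C)C(C)(C)C)C(C)(C)C1(CC[P+](c2ccccc2)(c2ccccc2)c2ccccc2)OCCO1.[Br-] | intermediate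
17 | (3S)-3-{[(tert-butyldimethylsilyl)oxy]methyl}-4-methyl-4-{2-[2-(triphenyl-λ5-phosphanylidene)ethyl]-1,3-dioxolan-2-yl}pentan-2-one (ylide) | CC(=O)[C@H](CO[Si](C)(C)C(C)(C)C)C(C)(C)C1(CC=P(c2ccccc2)(c2ccccc2)c2ccccc2)OCCO1 | intermediate
18 | tert-butyl(dimethyl){[(9S)-8,10,10-trimethyl-1,4-dioxaspiro[4.5]dec-7-en-9-yl]methoxy}silane | CC1=CCC2(OCCO2)C(C)(C)[C@H]1CO[Si](C)(C)C(C)(C)C | intermediate
19 | (3S)-3-(hydroxymethyl)-2,2,4-trimethylcyclohex-4-en-1-one | CC1=CCC(=O)C(C)(C)[C@H]1CO | intermediate
20 | umbelliferone (7-hydroxy-2H-chromen-2-one) | Oc1ccc2ccc(=O)oc2c1 | starting material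
21 | 7-{[(1S)-2,6,6-trimethyl-5-oxocyclohex-2-en-1-yl]methoxy}-2H-chromen-2-one | CC1=CCC(=O)C(C)(C)[C@H]1COc1ccc2ccc(=O)oc2c1 | intermediate
22 | 7-{[(1S,5R)-5-hydroxy-2,6,6-trimethylcyclohex-2-en-1-yl]methoxy}-2H-chromen-2-one | CC1=CC[C@@H](O)C(C)(C)[C@H]1COc1ccc2ccc(=O)oc2c1 | intermediate
23 | (2R)-2-methylbutanoic acid | CC[C@@H](C)C(=O)O | starting material
24 | (1R,5S)-4,6,6-trimethyl-5-{[(2-oxo-2H-chromen-7-yl)oxy]methyl}cyclohex-3-en-1-yl (2R)-2-methylbutanoate | CC[C@@H](C)C(=O)O[C@@H]1CC=C(C)[C@H](COc2ccc3ccc(=O)oc3c2)C1(C)C | target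

**Step count and risks**

Total step count: 12. Longest linear sequence: 12 steps (1 → 24).

Steps most likely to fail:

1. Step 8 (proposed new method). Hydrogen abstraction may occur at other C–H bonds (silyl ether CH2, dioxolane CH2) or too slowly at the hindered acetal position. The vinylphosphonium salt may oligomerise by radical chain growth. The ketone may enolise during ylide formation, with epimerisation or β-elimination of the silyloxy group. Fallback with known chemistry, setting out from 14 and returning at 24: Wittig methylenation of 14 (Ph3P=CH2, THF) would give the isopropenyl acetal F1, and neutral transacetalisation (catalytic iodine, acetone) would free the aldehyde F2. Reagent-controlled allylation with (+)-B-allyldiisopinocampheylborane (Et2O, −78 °C; NaOH/H2O2) would form the C-1–C-2 bond and the (R) carbinol of the dienol F3. Ring-closing metathesis with the second-generation Grubbs catalyst (CH2Cl2, 40 °C) would close C-3=C-4 to the cyclohexenol silyl ether F4. DCC/DMAP esterification with 23 would give the silyl ether ester F5, HF·pyridine the hydroxy ester F6, and Mitsunobu etherification of F6 with 20 (PPh3, DIAD) would give 24.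

2. Step 11. Facial selectivity of hydride delivery may be poor, giving the trans alcohol, and the coumarin may be partly reduced. Fallback, setting out from 21 and returning at 22 with no new compound: catalyst-controlled reduction with (S)-2-methyl-CBS-oxazaborolidine and catecholborane (toluene, −78 °C), in which the oxazaborolidine, reading the gem-dimethyl carbon as the large group, selects the carbonyl face instead of the ring conformation.

3. Step 6. Hydroperoxide may attack the ring carbonyl of the very hindered imide (endocyclic cleavage and loss of the acyl fragment), or hydrolysis may be slow enough for the silyl ether to be lost. Fallback, setting out from 10 and returning at 14: lithium benzylthiolate (BnSH, n-BuLi, THF, 0 °C), which attacks only the exocyclic carbonyl of hindered imides, would give the S-benzyl thioester F7, and lithium dimethylcuprate (Me2CuLi, Et2O, −78 °C) would convert F7 directly into ketone 14 without passing through acid 12.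

Further compounds
F1 | step 8 | tert-butyl{[(2S)-2-[2-(1,3-dioxolan-2-yl)propan-2-yl]-3-methylbut-3-en-1-yl]oxy}dimethylsilane | C=C(C)[C@H](CO[Si](C)(C)C(C)(C)C)C(C)(C)C1OCCO1
F2 | step 8 | (3S)-3-{[(tert-butyldimethylsilyl)oxy]methyl}-2,2,4-trimethylpent-4-enal | C=C(C)[C@H](CO[Si](C)(C)C(C)(C)C)C(C)(C)C=O
F3 | step 8 | (4R,6S)-6-{[(tert-butyldimethylsilyl)oxy]methyl}-5,5,7-trimethylocta-1,7-dien-4-ol | C=CC[C@@H](O)C(C)(C)[C@@H](CO[Si](C)(C)C(C)(C)C)C(C)=C
F4 | step 8 | (1R,5S)-5-{[(tert-butyldimethylsilyl)oxy]methyl}-4,6,6-trimethylcyclohex-3-en-1-ol | CC1=CC[C@@H](O)C(C)(C)[C@H]1CO[Si](C)(C)C(C)(C)C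
F5 | step 8 | (1R,5S)-5-{[(tert-butyldimethylsilyl)oxy]methyl}-4,6,6-trimethylcyclohex-3-en-1-yl (2R)-2-methylbutanoate | CC[C@@H](C)C(=O)O[C@@H]1CC=C(C)[C@H](CO[Si](C)(C)C(C)(C)C)C1(C)C
F6 | step 8 | (1R,5S)-5-(hydroxymethyl)-4,6,6-trimethylcyclohex-3-en-1-yl (2R)-2-methylbutanoate | CC[C@@H](C)C(=O)O[C@@H]1CC=C(C)[C@H](CO)C1(C)C
F0 | step 11 | none | none
F7 | step 6 | S-benzyl (2S)-2-{[(tert-butyldimethylsilyl)oxy]methyl}-3-(1,3-dioxolan-2-yl)-3-methylbutanethioate | O=C(SCc1ccccc1)[C@H](CO[Si](C)(C)C(C)(C)C)C(C)(C)C1OCCO1
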